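Structural features

The target 16 is a fully acylated methyl shikimate: one cyclohex-1-ene ring with a methyl ester on C1 (conjugated with C1=C2), three contiguous acyloxy stereocentres C3 (R), C4 (S), C5 (R), and a methylene C6. O3 is allylic and carries acetyl; O4 is cis to O3 and carries (R)-2-methylbutanoyl; O5 is trans to O4 and carries (S)-3-methylpentanoyl. The two side-chain stereocentres are isolated from the ring: the one in the 2-methylbutanoyl group is α to a carbonyl and can epimerise, the one in the 3-methylpentanoyl group is β and robust. Fragile points are the allylic C3 acetate γ to the enoate (ionisable, and two eliminations away from a benzoate), the vicinal esters (1,2-acyl migration once a neighbouring hydroxyl is free, fastest across the cis O3/O4 pair), and the four esters, which exclude strong nucleophiles late in the route. The carbon skeleton is simple; the real difficulty is to place three different acyl groups on three neighbouring secondary oxygens while the cis-then-trans C3/C4/C5 triad is controlled. The key step exploits two facts: C1=C2–C3 is an allyl unit capped by the ester on C1, and the C3–O and C4–O bonds are cis. That is the signature of a net-retentive (double-inversion) opening of a C3–C4 epoxide through an η3-allylpalladium complex over C1–C3, with acetic acid as the nucleophile that makes the ring C3–O bond instead of an O–acyl bond. The trans C4/C5 relation is handled in the same spirit, by an invertive C5–O bond formation with the carboxylic acid as nucleophile, on an intermediate whose relative configuration is fixed by a temporary oxygen bridge between C5 and C2.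

Logic of the disconnections

Atom labels C1–C6 and O3–O5 are those of the ring of 16. In 3, 4, 5 and 6 the atoms C1 to C6 sit at bicyclic positions 2, 1, 6, 5, 4 and 3, and O5 is the bridge oxygen.

16 to 13 and 14. The bond cut is the acyl C–O bond between O4 and the carbonyl carbon of the 2-methylbutanoyl group. It is cut last because O4 is the one oxygen that leaves the key step as a free hydroxyl, so an ordinary esterification is unambiguous there, and because the epimerisable α-stereocentre of 14 then sees no base or metal. The gain is one ester and one side-chain stereocentre. The forward step must acylate a hydroxyl flanked by two esters faster than the cis acetate migrates from O3 to O4, and without epimerising 14.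

13 to 10 and 11 (key disconnection). The bond cut is the ring C3–O bond, not the O–acetyl bond, and O4 is reconnected to C3 as a C3–C4 epoxide. In one sentence, 13 arises from 10 and 11 by palladium-catalysed C3–O bond formation with net retention, whereas the conventional plan makes no ring C–O bond at all. The gain is that the configuration at C3, the cis C3/C4 relation and the distinction between O3 and O4 all become consequences of one mechanism. The forward step must ionise C3 with inversion, return acetate to C3 (not C1) with a second inversion, and do so faster than β-hydride elimination, in the presence of the C5 ester.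

10 to 7 and 8. The bond cut is the ring C5–O bond, with inversion at C5. The cut turns the trans relation between the epoxide and O5 in 10 into the cis relation in 7, which is the relation that an oxygen-bridged bicycle delivers; 8 again makes its own carbinol C–O bond. The gain is one ester, one side-chain stereocentre, and a precursor whose three ring stereocentres are all cis. The forward step must be a clean SN2 at a secondary carbon next to an epoxide, without elimination toward C6.

7 to 5. In the retrosynthetic sense the C1=C2 π bond is exchanged for a bond between O5 and C2; the forward step breaks that C2–O bond. The reason is that in 5 the oxygen that becomes O5 bridges C2 and C5, a ring that is absent from 16 and is built only to lock C5 and the epoxide carbons into one rigid framework. The gain is a compact bicycle with sharply different faces in place of an alkene and a free hydroxyl. The forward step requires that the ester enolate 6 expel the bridge oxygen faster than it attacks the epoxide.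

5 to 4. The bonds cut are the two epoxide C–O bonds at C3 and C4. The reason is that the C3=C4 bond of 4 has one open face, on the side of the oxygen bridge. The gain is two stereocentres. The forward step must be exo-selective and must leave the bridge intact.

4 to 3. The bond cut is the bond between the acyl carbon on C1 and the methoxy oxygen, in exchange for the imide C–N bond of 3. This is a tactical change: the imide is needed for two-point binding in the cycloaddition, the methyl ester for the enolate step and for 16. Nothing is gained in complexity. The forward step must cleave the exocyclic carbonyl under conditions too mild for bridge elimination or cycloreversion.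

3 to 1 and 2. The bonds cut are the two σ bonds C1–C2 and C5–C6, made together in a [4+2] cycloaddition. The reason is that all six ring carbons and O5 come from two flat, achiral, purchasable compounds in the only step that sets absolute configuration. The gain is complete. The forward step needs control of the enantioface of 2, endo selectivity, and a temperature low enough to prevent cycloreversion.

Other disconnections considered

Alternative 1: The cut that comes to mind first is that of the three O–acyl bonds of 16, that is, stepwise acylation of methyl shikimate A1. O3 and O4 would be masked as the acetonide A2, O5 esterified with 8, the acetonide removed, O3 acetylated selectively through a cyclic orthoester that opens to the axial ester, and O4 esterified with 14. The forward key step is a regioselective mono-acylation of a cis-diol. This plan makes no ring stereocentre; its whole content is protecting-group traffic and a kinetic distinction between two hydroxyls whose mono-esters can interconvert by 1,2-acyl migration. It needs about as many operations as the chosen route and depends on a natural product for the ring. In the chosen plan the O3/O4 question is answered by the mechanism of the C3–O bond formation.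

Alternative 2: C3–O and C4–O are cut together as two hydroxyls. The forward key step is an osmium-catalysed cis-dihydroxylation (OsO4, NMO) of the diene ester A3 on the face anti to the C5 ester. A3 would come from the mirror-image cycloadduct series by opening the oxygen bridge before any oxidation and esterifying O5 with retention. The step creates C3 and C4 in one operation, but as two free hydroxyls that must then be told apart, which returns the problem of Alternative 1. Its face selectivity would rest on one stereocentre of a nearly planar cyclohexadiene, and A3 is a cyclohexadienyl ester one elimination away from a benzoate. The chosen plan keeps the bridge until the oxidation is done, so the face is fixed by a rigid bicycle, and makes O3 and O4 different at the moment C3–O is formed.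

Alternative 3: The C1=C2 bond is cut. The forward key step is a ring-closing metathesis of the acyclic triester A4 with the second-generation Grubbs catalyst RuCl2(=CHPh)(PCy3)(H2IMes), A4 being assembled from a carbohydrate-derived erythro,threo-triol and an acrylate unit. The ring closure is plausible but solves the least difficult part of 16. The stereotriad would be bought with a sugar whose hydroxyls are not differentiated in the required way, so the three esters could only be placed after several protecting-group steps. The metathesis would have to join a 1,1-disubstituted acrylate to an alkene bearing an allylic ester, both reluctant partners. The chosen route obtains ring, oxygen pattern and absolute configuration from one catalytic cycloaddition of 1 and 2.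

Key step: step 6

Assumption on materials: 8 and 14 are taken as purchasable single enantiomers.
Assumption on step 1: the (S,S)-ligand is taken to give the (1S,2S,4S)-endo adduct, as the square-planar chelate model of the catalyst predicts; if the sense were opposite, the (R,R)-ligand would be used with no other change.
Numbering: steps 1 to 4 use bicyclic numbering for 3 to 6; from 7 on the ring numbering of 16 is used (bicyclic C2, C1, C6, C5, C4, C3 = ring C1, C2, C3, C4, C5, C6).

Step 1
Reactants: 1 furan; 2 3-acryloyl-1,3-oxazolidin-2-one
Product: 3 3-[(1S,2S,4S)-7-oxabicyclo[2.2.1]hept-5-ene-2-carbonyl]-1,3-oxazolidin-2-one (endo adduct)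
Conditions: [Cu((S,S)-tBu-box)](SbF6)2 (5 mol%; tBu-box = 2,2'-(propane-2,2-diyl)bis[(4S)-4-tert-butyl-4,5-dihydro-1,3-oxazole]), 1 in excess, CH2Cl2, −78 °C; cold filtration through silica, recrystallisation
Reagents that add atoms: none
Why: Asymmetric Diels–Alder reaction under a chiral Lewis acid of divalent copper: 2 chelates the metal through both carbonyls in its s-cis form, one face of the acryloyl group is shielded by a tert-butyl group of the ligand, and 1 should add endo to the open face to set (1S,2S,4S). The low temperature suppresses cycloreversion; the minor exo adduct carries the opposite bridgehead configuration and has to be removed by the recrystallisation, because C2 is lost later.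

Step 2
Reactants: 3 3-[(1S,2S,4S)-7-oxabicyclo[2.2.1]hept-5-ene-2-carbonyl]-1,3-oxazolidin-2-one
Product: 4 methyl (1S,2S,4S)-7-oxabicyclo[2.2.1]hept-5-ene-2-carboxylate
Conditions: MeOMgBr (from MeMgBr and MeOH), MeOH–CH2Cl2, 0 °C; aq. NH4Cl
Reagents that add atoms: methanol (delivered as methoxymagnesium bromide), CO
Why: Transesterification of an N-acyl oxazolidinone by a magnesium alkoxide; magnesium chelation activates the exocyclic carbonyl, and the reagent is too weakly basic at 0 °C to start elimination of the bridge. Partial epimerisation at C2 would be harmless, since the bridgeheads are untouched and C2 becomes trigonal in step 4.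

Step 3
Reactants: 4 methyl (1S,2S,4S)-7-oxabicyclo[2.2.1]hept-5-ene-2-carboxylate
Product: 5 methyl (1R,2S,4S,5S,6R)-5,6-epoxy-7-oxabicyclo[2.2.1]heptane-2-carboxylate (exo epoxide)
Conditions: mCPBA, CH2Cl2, 0 °C to rt
Reagents that add atoms: mCPBA (3-chloroperoxybenzoic acid), O=C(OO)c1cccc(Cl)c1
Why: Prilezhaev epoxidation; the peracid should reach C5=C6 only from the exo face, on the side of the oxygen bridge, because the endo face is covered by the C2–C3 bridge and the endo ester. This sets the two epoxide carbons (ring C4 and C3) relative to the bridgeheads, and the product can no longer undergo cycloreversion.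

Step 4
Reactants: 5 methyl (1R,2S,4S,5S,6R)-5,6-epoxy-7-oxabicyclo[2.2.1]heptane-2-carboxylate
Product: 7 methyl (3R,4S,5S)-3,4-epoxy-5-hydroxycyclohex-1-ene-1-carboxylate, via lithium ester enolate 6 (not isolated)
Conditions: LiN(SiMe3)2 (1.1 equiv), THF, −78 °C to 0 °C; AcOH
Reagents that add atoms: none
Why: E1cB β-elimination: the ester enolate 6 expels the bridging alkoxide from the adjacent bridgehead, which cleaves the temporary oxygen bridge, creates C1=C2 and releases the bridge oxygen as the C5 hydroxyl on the same face as the epoxide. No stereocentre is formed or touched, and the cis arrangement of alkoxide and epoxide excludes a Payne rearrangement.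

Step 5
Reactants: 7 methyl (3R,4S,5S)-3,4-epoxy-5-hydroxycyclohex-1-ene-1-carboxylate; 8 (S)-3-methylpentanoic acid
Product: 10 methyl (3R,4S,5R)-3,4-epoxy-5-{[(3S)-3-methylpentanoyl]oxy}cyclohex-1-ene-1-carboxylate, via alkoxyphosphonium carboxylate 9 (not isolated)
Conditions: PPh3, DIAD, THF, 0 °C to rt
Reagents that add atoms: none
Why: Mitsunobu reaction: the C5 hydroxyl is activated as the alkoxyphosphonium ion 9 and displaced by the carboxylate of 8 in an SN2 step, so C5 is inverted from S to R and the ester ends up trans to the epoxide. The nucleophile enters on the face away from the epoxide oxygen, which is cis to the leaving group and cannot participate; the β-stereocentre of 8 is not at risk.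

Step 6
Reactants: 10 methyl (3R,4S,5R)-3,4-epoxy-5-{[(3S)-3-methylpentanoyl]oxy}cyclohex-1-ene-1-carboxylate; 11 acetic acid
Product: 13 methyl (3R,4S,5R)-3-acetoxy-4-hydroxy-5-{[(3S)-3-methylpentanoyl]oxy}cyclohex-1-ene-1-carboxylate, via allylpalladium alkoxide zwitterion 12 (not isolated)
Conditions: Pd(PPh3)4 (5 mol%), 11 (3 equiv), THF, 0 °C
Reagents that add atoms: none
Why: Tsuji–Trost reaction of a vinyl epoxide with a carboxylic acid pronucleophile, a known reaction type for cyclic diene monoepoxides and γ,δ-epoxy enoates. Zerovalent palladium binds C1=C2 of 10 on the face opposite the epoxide oxygen and ionises the allylic C3–O bond with inversion, which gives the zwitterion 12, an η3-allyl complex over C1–C2–C3 with the alkoxide left on C4. The alkoxide is protonated by 11, and the acetate so formed attacks the allyl ligand from outside, on the face opposite palladium, in a second inversion. No ring is closed; the only ring event is the opening of the oxirane. The one new stereocentre, C3, is therefore controlled by the epoxide configuration through double inversion (net retention, R), so the acetate must come out cis to the C4 hydroxyl, whose C–O bond is never broken; C5 is a spectator. The regioselectivity that the step needs, C3 and not C1, is secured by the ester on C1: C1 is the fully substituted allyl terminus, attack at C3 restores the conjugated enoate, and because carboxylate addition is reversible under palladium a C1 adduct would be re-ionised and funnelled to the C3 acetate. Re-ionisation of 13 itself leads back to the same allyl complex and the same product, and β-hydride elimination is held back by the low temperature and the excess of 11. In one operation the step makes the C3–O bond with its acetyl group attached, fixes the cis C3/C4 relation and leaves O4 as the only free hydroxyl.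

Step 7
Reactants: 13 methyl (3R,4S,5R)-3-acetoxy-4-hydroxy-5-{[(3S)-3-methylpentanoyl]oxy}cyclohex-1-ene-1-carboxylate; 14 (R)-2-methylbutanoic acid
Product: 16 methyl (3R,4S,5R)-3-acetoxy-4-{[(2R)-2-methylbutanoyl]oxy}-5-{[(3S)-3-methylpentanoyl]oxy}cyclohex-1-ene-1-carboxylate, via O-acylisourea 15 (not isolated)
Conditions: DIC, DMAP (10 mol%), CH2Cl2, 0 °C to rt
Reagents that add atoms: none
Why: Steglich esterification of the only free hydroxyl; no ring stereocentre is touched. Carbodiimide activation of 14 avoids the acid chloride and amine combination that could epimerise its α-carbon through a ketene, and low temperature with catalytic DMAP should keep O-acylation ahead of migration of the cis acetate from O3 to O4.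

Compound list

1 | furan | c1ccoc1 | starting material
2 | 3-acryloyl-1,3-oxazolidin-2-one | C=CC(=O)N1CCOC1=O | starting material
3 | 3-[(1S,2S,4S)-7-oxabicyclo[2.2.1]hept-5-ene-2-carbonyl]-1,3-oxazolidin-2-one (endo adduct) | O=C(N1CCOC1=O)[C@H]2C[C@H]3C=C[C@@H]2O3 | intermediate
4 | methyl (1S,2S,4S)-7-oxabicyclo[2.2.1]hept-5-ene-2-carboxylate (endo ester) | COC(=O)[C@H]1C[C@H]2C=C[C@@H]1O2 | intermediate
5 | methyl (1R,2S,4S,5S,6R)-5,6-epoxy-7-oxabicyclo[2.2.1]heptane-2-carboxylate (exo epoxide, endo ester) | COC(=O)[C@H]1C[C@H]2[C@@H]3O[C@@H]3[C@@H]1O2 | intermediate
6 | lithium ester enolate of 5 (O-lithio ketene acetal at bicyclic C2, enolate geometry not defined) | COC(O[Li])=C1C[C@H]2[C@@H]3O[C@@H]3[C@@H]1O2 | intermediate (not isolated)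
7 | methyl (3R,4S,5S)-3,4-epoxy-5-hydroxycyclohex-1-ene-1-carboxylate (epoxide cis to the hydroxyl) | COC(=O)C1=C[C@H]2O[C@H]2[C@@H](O)C1 | intermediate
8 | (S)-3-methylpentanoic acid | CC[C@H](C)CC(=O)O | starting material
9 | alkoxyphosphonium salt of 7 (C5–O–PPh3 cation, (S)-3-methylpentanoate counter-ion) | COC(=O)C1=C[C@H]2O[C@H]2[C@@H](O[P+](c3ccccc3)(c3ccccc3)c3ccccc3)C1.CC[C@H](C)CC(=O)[O-] | intermediate (not isolated)
10 | methyl (3R,4S,5R)-3,4-epoxy-5-{[(3S)-3-methylpentanoyl]oxy}cyclohex-1-ene-1-carboxylate (epoxide trans to the ester) | COC(=O)C1=C[C@H]2O[C@H]2[C@H](OC(=O)C[C@@H](C)CC)C1 | intermediate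
11 | acetic acid | CC(=O)O | starting material
12 | zwitterionic allylpalladium alkoxide from 10 (bis(triphenylphosphine)palladium on the face opposite O4, drawn as the C3 σ-form; alkoxide at C4) | COC(=O)C1=C[C@H]([Pd-]([P+](c2ccccc2)(c2ccccc2)c2ccccc2)[P+](c2ccccc2)(c2ccccc2)c2ccccc2)[C@@H]([O-])[C@H](OC(=O)C[C@@H](C)CC)C1 | intermediate (not isolated)
13 | methyl (3R,4S,5R)-3-acetoxy-4-hydroxy-5-{[(3S)-3-methylpentanoyl]oxy}cyclohex-1-ene-1-carboxylate | COC(=O)C1=C[C@@H](OC(C)=O)[C@@H](O)[C@H](OC(=O)C[C@@H](C)CC)C1 | intermediate
14 | (R)-2-methylbutanoic acid | CC[C@@H](C)C(=O)O | starting material
15 | O-[(2R)-2-methylbutanoyl]-N,N'-diisopropylisourea | CC[C@@H](C)C(=O)OC(=NC(C)C)NC(C)C | intermediate (not isolated)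
16 | methyl (3R,4S,5R)-3-acetoxy-4-{[(2R)-2-methylbutanoyl]oxy}-5-{[(3S)-3-methylpentanoyl]oxy}cyclohex-1-ene-1-carboxylate (CNP0188172.1) | CC[C@H](C)CC(=O)O[C@@H]1CC(C(=O)OC)=C[C@@H](OC(C)=O)[C@H]1OC(=O)[C@H](C)CC | target

Total number of steps: 7. Longest linear sequence: 7 steps, from 1 and 2 to 16; 8, 11 and 14 are purchased and enter in steps 5, 6 and 7.

Least certain, first: step 6 (key step). What is most likely to go wrong is β-hydride elimination from the allylpalladium intermediate, toward C4–H or C6–H, outrunning capture by acetate. Ionisation may also be slow because palladium must bind on the ring face that carries the C5 ester, and stereospecificity could erode through palladium-for-palladium exchange at the allyl complex. The fallback leaves allylpalladium chemistry altogether and makes C3–O and C4–O by osmylation on the bicycle. It sets out from 4. An exo-selective dihydroxylation (OsO4 cat., NMO, acetone–water) should give methyl 5,6-exo-dihydroxy-7-oxabicyclo[2.2.1]heptane-2-carboxylate F1. Acetalisation (2,2-dimethoxypropane, TsOH) would give its acetonide F2, and LiN(SiMe3)2 the bridge-opened methyl 3,4-O-isopropylidene-5-epi-shikimate F3. Mitsunobu inversion with 8 would give methyl 3,4-O-isopropylidene-5-O-[(3S)-3-methylpentanoyl]shikimate F4, and aqueous acetic acid the diol methyl 5-O-[(3S)-3-methylpentanoyl]shikimate F5. Exchange with trimethyl orthoacetate (PPTS, CH2Cl2) would give the cyclic orthoester methyl 3,4-O-(1-methoxyethylidene)-5-O-[(3S)-3-methylpentanoyl]shikimate F6. Its mild aqueous acid hydrolysis is expected to open to the axial ester, that is, the C3 acetate, and so to come back to the route at 13.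

Least certain, second: step 5. What is most likely to go wrong is E2 loss of the activated C5 oxygen toward C6, or slow protonation of the betaine by the weakly acidic aliphatic acid, which lets the hydrazide compete as the nucleophile. The fallback separates activation from substitution. It sets out from 7: MsCl and Et3N (CH2Cl2, 0 °C) would give methyl 3,4-epoxy-5-(methanesulfonyloxy)cyclohex-1-ene-1-carboxylate F7 with the configuration of 7. Cesium (S)-3-methylpentanoate (from 8 and Cs2CO3; 18-crown-6, toluene, 60 °C) should displace the sulfonate with inversion and return to the route at 10.

Least certain, third: step 4. What is most likely to go wrong is attack of the enolate carbon on the neighbouring epoxide carbon (closure of a three-membered ring), or base-induced isomerisation of the epoxide, competing with expulsion of the bridge oxygen, because the bridge C–O bond is only partly aligned with the enolate π system. The fallback reverses the order of bridge opening and epoxidation. It sets out from 4: LiN(SiMe3)2 (THF, −78 °C to 0 °C) should give methyl (5S)-5-hydroxycyclohexa-1,3-diene-1-carboxylate F8. A hydroxyl-directed (Henbest) epoxidation with mCPBA, regioselective for the more electron-rich C3=C4 bond next to the carbinol and cis to the hydrogen-bonding hydroxyl, would return to the route at 7.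

Further compounds

F1 | step 6 | methyl 5,6-exo-dihydroxy-7-oxabicyclo[2.2.1]heptane-2-carboxylate (exo-cis-diol of 4) | COC(=O)[C@H]1C[C@H]2[C@H](O)[C@H](O)[C@@H]1O2
F2 | step 6 | acetonide of F1 (5,6-exo-isopropylidenedioxy) | COC(=O)[C@H]1C[C@H]2[C@@H]3OC(C)(C)O[C@@H]3[C@@H]1O2
F3 | step 6 | methyl 3,4-O-isopropylidene-5-epi-shikimate | COC(=O)C1=C[C@H]2OC(C)(C)O[C@H]2[C@@H](O)C1
F4 | step 6 | methyl 3,4-O-isopropylidene-5-O-[(3S)-3-methylpentanoyl]shikimate | COC(=O)C1=C[C@H]2OC(C)(C)O[C@H]2[C@H](OC(=O)C[C@@H](C)CC)C1
F5 | step 6 | methyl 5-O-[(3S)-3-methylpentanoyl]shikimate | COC(=O)C1=C[C@@H](O)[C@@H](O)[C@H](OC(=O)C[C@@H](C)CC)C1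
F6 | step 6 | methyl 3,4-O-(1-methoxyethylidene)-5-O-[(3S)-3-methylpentanoyl]shikimate (both epimers at the orthoester carbon) | COC(=O)C1=C[C@H]2OC(C)(OC)O[C@H]2[C@H](OC(=O)C[C@@H](C)CC)C1
F7 | step 5 | methyl 3,4-epoxy-5-(methanesulfonyloxy)cyclohex-1-ene-1-carboxylate (C5 mesylate of 7, configuration of 7) | COC(=O)C1=C[C@H]2O[C@H]2[C@@H](OS(C)(=O)=O)C1
F8 | step 4 | methyl (5S)-5-hydroxycyclohexa-1,3-diene-1-carboxylate | COC(=O)C1=CC=C[C@@H](O)C1
A1 | alternative 1 | methyl shikimate | COC(=O)C1=C[C@@H](O)[C@@H](O)[C@H](O)C1
A2 | alternative 1 | methyl 3,4-O-isopropylidene-shikimate | COC(=O)C1=C[C@H]2OC(C)(C)O[C@H]2[C@H](O)C1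
A3 | alternative 2 | methyl (5R)-5-{[(3S)-3-methylpentanoyl]oxy}cyclohexa-1,3-diene-1-carboxylate | COC(=O)C1=CC=C[C@H](OC(=O)C[C@@H](C)CC)C1
A4 | alternative 3 | methyl (4R,5S,6R)-6-acetoxy-5-{[(2R)-2-methylbutanoyl]oxy}-4-{[(3S)-3-methylpentanoyl]oxy}-2-methylideneoct-7-enoate | C=C(C(=O)OC)C[C@@H](OC(=O)C[C@@H](C)CC)[C@H](OC(=O)[C@H](C)CC)[C@H](OC(C)=O)C=C
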